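**Plan**

- Retrosynthesis: the acetonide C–O bonds are cut first, then the C3–C3a and N1–C2 bonds of ring A (giving 2-iodoaniline and an internal alkyne), then the C1'–C3 bond to ring B (indole plus an alkynyl epoxide), the epoxide oxygen, and the C(sp)–C(sp2) bond of an enyne.
- Forward: but-3-ynyl acetate and (E)-3-iodoallyl alcohol are joined, the enyne is epoxidised, indole (ring B, used intact) is attached at the propargylic carbon, the diol is masked, ring A is annulated last and the diol is released.
- Enabling feature: in ring A, C3 carries the unbranched CH2CH2OAc chain and C2 carries the α-branched methine C1' (bearing ring B and the oxygenated carbon C2'). This size contrast between the two alkyne substituents fixes the direction of alkyne insertion.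
- Stereochemistry: one Sharpless epoxidation with D-(−)-diethyl tartrate sets both centres as the (2R,3R)-trans-epoxide. C2' keeps its C–O bond and C1' is set by inversion when indole opens the epoxide; no later step touches either centre.

Key step: step 8

Remark: the target is read as the (1'S,2'S) isomer (C1' = methine between the two indoles, C2' = secondary carbinol). In the alkyne intermediates the same spatial arrangement at C1' is labelled R only because the CIP ranking changes.

**Route**

Step 1
Reactants: 1 but-3-yn-1-ol
Product: 2 but-3-yn-1-yl acetate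
Conditions: Ac2O, pyridine, DMAP (cat.), CH2Cl2, 0 °C to rt
Reagents that add atoms: acetic anhydride, CC(=O)OC(C)=O
Why: DMAP-catalysed O-acetylation (nucleophilic acyl substitution) of an unhindered primary alcohol is routine and installs the acetate of the target at the outset, so this hydroxyl never needs a separate protecting group.

Step 2
Reactants: 3 prop-2-yn-1-ol (propargyl alcohol)
Product: 4 (E)-3-(tributylstannyl)prop-2-en-1-ol
Conditions: Bu3SnH (1.3 equiv), AIBN (cat.), neat, 80 °C; chromatography
Reagents that add atoms: tributyltin hydride, CCCC[SnH](CCCC)CCCC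
Why: Radical hydrostannation of the terminal alkyne (AIBN initiation), in which reversible stannyl-radical addition at 80 °C should equilibrate the vinylstannanes toward the (E)-β isomer, separable from minor isomers by chromatography.

Step 3
Reactants: 4 (E)-3-(tributylstannyl)prop-2-en-1-ol
Product: 5 (E)-3-iodoprop-2-en-1-ol
Conditions: I2, CH2Cl2, 0 °C
Reagents that add atoms: iodine, II
Why: Iododestannylation (electrophilic ipso-substitution at the vinyl–tin bond) should replace tin by iodine with retention of the E geometry.

Step 4
Reactants: 2 but-3-yn-1-yl acetate; 5 (E)-3-iodoprop-2-en-1-ol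
Product: 6 (E)-7-hydroxyhept-5-en-3-yn-1-yl acetate
Conditions: PdCl2(PPh3)2 (2 mol %), CuI (4 mol %), Et3N, THF, rt
Reagents that add atoms: none
Why: Sonogashira coupling of a terminal alkyne with a vinyl iodide proceeds with retention of alkene geometry at room temperature and tolerates both the free allylic alcohol and the acetate.

Step 5
Reactants: 6 (E)-7-hydroxyhept-5-en-3-yn-1-yl acetate
Product: 7 4-[(2R,3R)-3-(hydroxymethyl)oxiran-2-yl]but-3-yn-1-yl acetate
Conditions: Ti(OiPr)4 (10 mol %), D-(−)-diethyl tartrate (12 mol %), t-BuOOH (2 equiv), 4 Å MS, CH2Cl2, −20 °C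
Reagents that add atoms: tert-butyl hydroperoxide, CC(C)(C)OO
Why: Sharpless asymmetric epoxidation of a primary (E)-allylic alcohol, in which the titanium–D-(−)-tartrate catalyst should deliver oxygen to the face that gives the (2R,3R)-trans-epoxide (the mirror image of the (2S,3S) series obtained with L-(+)-tartrate), setting both stereocentres while the alkyne stays inert.

Step 6
Reactants: 7 4-[(2R,3R)-3-(hydroxymethyl)oxiran-2-yl]but-3-yn-1-yl acetate; 8 indole
Product: 9 (5R,6S)-6,7-dihydroxy-5-(1H-indol-3-yl)hept-3-yn-1-yl acetate
Conditions: indole (1.5 equiv), InBr3 (10 mol %), CH2Cl2, −20 °C to rt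
Reagents that add atoms: none
Why: Friedel–Crafts opening of a Lewis-acid-activated epoxide by indole C3, as established for aryl oxiranes and glycidic esters, should occur in SN2 fashion at the propargylic epoxide carbon (the alkyne stabilises developing positive charge, the CH2OH-bearing carbon is inductively deactivated), so C1' is set by inversion and C2' keeps its C–O bond.

Step 7
Reactants: 9 (5R,6S)-6,7-dihydroxy-5-(1H-indol-3-yl)hept-3-yn-1-yl acetate
Product: 10 (5R)-5-[(4S)-2,2-dimethyl-1,3-dioxolan-4-yl]-5-(1H-indol-3-yl)pent-3-yn-1-yl acetate
Conditions: 2,2-dimethoxypropane, PPTS (cat.), acetone, rt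
Reagents that add atoms: 2,2-dimethoxypropane, COC(C)(C)OC
Why: Acid-catalysed transacetalisation should give the five-membered acetonide of the only 1,2-diol without touching either stereocentre, masking the hydroxyls and enlarging the branched alkyne substituent ahead of the annulation.

Step 8
Reactants: 10 (5R)-5-[(4S)-2,2-dimethyl-1,3-dioxolan-4-yl]-5-(1H-indol-3-yl)pent-3-yn-1-yl acetate; 11 2-iodoaniline
Product: 12 2-[2-[(S)-[(4S)-2,2-dimethyl-1,3-dioxolan-4-yl](1H-indol-3-yl)methyl]-1H-indol-3-yl]ethyl acetate
Conditions: 2-iodoaniline (1.5 equiv), Pd(OAc)2 (5 mol %), LiCl (1 equiv), Na2CO3 (3 equiv), DMF, 100 °C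
Reagents that add atoms: none
Why: Larock heteroannulation: Pd(OAc)2 is reduced in situ to zerovalent palladium, which inserts into the C–I bond of 11, and the resulting arylpalladium iodide (divalent palladium) adds syn across the alkyne of 10. The aryl group goes to the alkyne carbon bearing CH2CH2OAc (forming C3–C3a) and palladium to the carbon bearing the branched methine, which becomes C2. The aniline nitrogen then replaces halide on palladium to give a six-membered azapalladacycle, and C–N reductive elimination forms N1–C2 and closes the pyrrole ring of ring A, so the ring arises by a [3+2] annulation in which C–C bond formation precedes C–N bond formation. No stereocentre is created; C1' and the dioxolane carbon are spectators, and the weak, poorly soluble carbonate base should leave the propargylic C–H of 10 untouched, so neither allene formation nor epimerisation is expected before insertion. The selectivity needed is the insertion regiochemistry, and it is secured by the size contrast between the α-branched carbon carrying ring B and the dioxolane and the unbranched CH2CH2OAc chain, the larger group preferring the position next to the long C–Pd bond over that next to the incoming aryl group. The closest known reaction type is the palladium-catalysed annulation of 2-iodoanilines with unsymmetrical internal alkynes, which tolerates esters, acetals and free N–H groups.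

Step 9
Reactants: 12 2-[2-[(S)-[(4S)-2,2-dimethyl-1,3-dioxolan-4-yl](1H-indol-3-yl)methyl]-1H-indol-3-yl]ethyl acetate
Product: 13 Colletotryptin C, 2-[2-[(1S,2S)-2,3-dihydroxy-1-(1H-indol-3-yl)propyl]-1H-indol-3-yl]ethyl acetate
Conditions: AcOH/H2O (4:1), 40 °C
Reagents that add atoms: none
Why: Acid-catalysed acetal hydrolysis of a terminal acetonide under conditions that should leave the primary acetate and both indoles intact, and since the C–O bonds at C2' and C3' are not broken the configuration is retained.

**Compound list**

1 | but-3-yn-1-ol | C#CCCO | starting material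
2 | but-3-yn-1-yl acetate | CC(=O)OCCC#C | intermediate
3 | prop-2-yn-1-ol (propargyl alcohol) | C#CCO | starting material
4 | (E)-3-(tributylstannyl)prop-2-en-1-ol | CCCC[Sn](CCCC)(CCCC)/C=C/CO | intermediate
5 | (E)-3-iodoprop-2-en-1-ol | OC/C=C/I | intermediate
6 | (E)-7-hydroxyhept-5-en-3-yn-1-yl acetate | CC(=O)OCCC#C/C=C/CO | intermediate
7 | 4-[(2R,3R)-3-(hydroxymethyl)oxiran-2-yl]but-3-yn-1-yl acetate | CC(=O)OCCC#C[C@H]1O[C@@H]1CO | intermediate
8 | indole | c1ccc2[nH]ccc2c1 | starting material
9 | (5R,6S)-6,7-dihydroxy-5-(1H-indol-3-yl)hept-3-yn-1-yl acetate | CC(=O)OCCC#C[C@H](c1c[nH]c2ccccc12)[C@H](O)CO | intermediate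
10 | (5R)-5-[(4S)-2,2-dimethyl-1,3-dioxolan-4-yl]-5-(1H-indol-3-yl)pent-3-yn-1-yl acetate | CC(=O)OCCC#C[C@H](c1c[nH]c2ccccc12)[C@H]1COC(C)(C)O1 | intermediate
11 | 2-iodoaniline | Nc1ccccc1I | starting material
12 | 2-[2-[(S)-[(4S)-2,2-dimethyl-1,3-dioxolan-4-yl](1H-indol-3-yl)methyl]-1H-indol-3-yl]ethyl acetate | CC(=O)OCCc1c([C@H](c2c[nH]c3ccccc23)[C@H]2COC(C)(C)O2)[nH]c2ccccc12 | intermediate
13 | Colletotryptin C | CC(=O)OCCc1c([C@H](c2c[nH]c3ccccc23)[C@H](O)CO)[nH]c2ccccc12 | target

**Step count**

Total: 9 steps. Longest linear sequence: 8 steps (from propargyl alcohol 3 through steps 2 to 9).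

**Steps most likely to fail**

1. Step 6. The activated epoxide may ionise to a propargylic cation before indole attacks, eroding the inversion at C1'. Attack may also drift to the CH2OH-bearing carbon or to the remote alkyne carbon (SN2' opening to an allene), and the Lewis acid may cyclise the product diol onto the alkyne. The fallback sets out from enyne 6 and returns at diol 9, setting each centre under catalyst control with known organocatalytic reactions. Oxidation of 6 with MnO2 in CH2Cl2 should give (E)-7-oxohept-5-en-3-yn-1-yl acetate F1. Iminium-catalysed conjugate Friedel–Crafts addition of indole 8 to F1 uses a chiral 5-benzyl-2-tert-butyl-3-methylimidazolidin-4-one trifluoroacetate salt, taken as the enantiomer that delivers the R adduct (by the usual facial model the (2R,5R) catalyst). This should give (R)-5-(1H-indol-3-yl)-7-oxohept-3-yn-1-yl acetate F2. Enamine-catalysed α-aminoxylation of F2 with nitrosobenzene and D-proline should give (5R,6S)-5-(1H-indol-3-yl)-7-oxo-6-(phenylaminooxy)hept-3-yn-1-yl acetate F3, which is reduced in the same flask with NaBH4 to (5R,6S)-7-hydroxy-5-(1H-indol-3-yl)-6-(phenylaminooxy)hept-3-yn-1-yl acetate F4. Cleavage of the N–O bond of F4 with Zn in AcOH should then give 9.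

2. Step 8. Regiocontrol may erode in the migratory insertion, with aryl adding to the alkyne carbon next to C1'. The propargylic C–H may isomerise to an allene or epimerise under hot basic conditions before insertion, and the arylpalladium species may be diverted into arylation of ring B. The fallback sets out from diol 9 and comes back at the target 13. The annulation with 11 is run on the unprotected diol (Pd(OAc)2, LiCl, KOAc, DMF, 100 °C). The free C2' hydroxyl can then bind the vinylpalladium centre in a five-membered chelate and reinforce placement of the oxygenated branch at C2, and the milder acetate base lowers the risk of isomerisation. Steps 7 and 9 are omitted and no compound outside the list is made (F0).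

3. Step 9. The electron-rich bis-indole may degrade under acid (protonation of ring B and fragmentation at the doubly activated methine), and the acetate may be partly lost during hydrolysis. The fallback sets out from diol 9 and comes back at 13, replacing the acid-labile acetonide by fluoride-labile silyl ethers. Silylation of 9 with TBSOTf and 2,6-lutidine in CH2Cl2 at −78 °C should give (5R,6S)-6,7-bis(tert-butyldimethylsilyloxy)-5-(1H-indol-3-yl)hept-3-yn-1-yl acetate F5. The same annulation with 11 (Pd(OAc)2, LiCl, Na2CO3, DMF, 100 °C) should give 2-[2-[(1S,2S)-2,3-bis(tert-butyldimethylsilyloxy)-1-(1H-indol-3-yl)propyl]-1H-indol-3-yl]ethyl acetate F6, with the bulkier branch further favouring the desired insertion. Desilylation of F6 with HF·pyridine in THF/pyridine at 0 °C to rt should give 13 without exposure to aqueous acid.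

**Further compounds**

F1 | step 6 | (E)-7-oxohept-5-en-3-yn-1-yl acetate | CC(=O)OCCC#C/C=C/C=O
F2 | step 6 | (R)-5-(1H-indol-3-yl)-7-oxohept-3-yn-1-yl acetate | CC(=O)OCCC#C[C@H](c1c[nH]c2ccccc12)CC=O
F3 | step 6 | (5R,6S)-5-(1H-indol-3-yl)-7-oxo-6-(phenylaminooxy)hept-3-yn-1-yl acetate | CC(=O)OCCC#C[C@H](c1c[nH]c2ccccc12)[C@H](ONc1ccccc1)C=O
F4 | step 6 | (5R,6S)-7-hydroxy-5-(1H-indol-3-yl)-6-(phenylaminooxy)hept-3-yn-1-yl acetate | CC(=O)OCCC#C[C@H](c1c[nH]c2ccccc12)[C@H](ONc1ccccc1)CO
F0 | step 8 | none | none
F5 | step 9 | (5R,6S)-6,7-bis(tert-butyldimethylsilyloxy)-5-(1H-indol-3-yl)hept-3-yn-1-yl acetate | CC(=O)OCCC#C[C@H](c1c[nH]c2ccccc12)[C@H](O[Si](C)(C)C(C)(C)C)CO[Si](C)(C)C(C)(C)C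
F6 | step 9 | 2-[2-[(1S,2S)-2,3-bis(tert-butyldimethylsilyloxy)-1-(1H-indol-3-yl)propyl]-1H-indol-3-yl]ethyl acetate | CC(=O)OCCc1c([C@H](c2c[nH]c3ccccc23)[C@H](O[Si](C)(C)C(C)(C)C)CO[Si](C)(C)C(C)(C)C)[nH]c2ccccc12
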